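The data come from a simulation from invented constants.

4 questions stand on this flask, and I answer them with one number.

the same everywhere: free catalyst 1.2 mM

|  | starting material | solid reagent | second catalyst | remark | time |
|---|---|---|---|---|---|
| Tuesday's | 0.067 M | 0.13 M | 2.5 mM | run made earlier |  |
| Sunday's | 0.15 M | 0.13 M | 2.5 mM | run made earlier |  |
| Friday's | 0.10 M | 0.13 M | 3.8 mM | run made earlier |  |
| flask | 0.10 M | 0.130 M | 2.5 mM |  | 5.0 d |

| run | time / d | side product / % | target / % |
|---|---|---|---|
| Tuesday's | 0.333 | 13.9 | 25.1 |
| Tuesday's | 0.625 | 19.9 | 41.6 |
| Tuesday's | 1.04 | 24.6 | 56.2 |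
| Tuesday's | 2.00 | 23.7 | 69.4 |
| Tuesday's | 4.00 | 25.2 | 74.7 |
| Sunday's | 0.333 | 25.6 | 20.6 |
| Sunday's | 1.04 | 38.8 | 44.8 |
| Sunday's | 1.67 | 41.2 | 52.9 |
| Sunday's | 3.00 | 41.7 | 58.1 |
| Sunday's | 4.00 | 41.3 | 58.6 |
| Friday's | 0.333 | 16.4 | 28.2 |
| Friday's | 1.04 | 24.9 | 59.7 |
| Friday's | 1.67 | 25.4 | 70.1 |
| Friday's | 3.00 | 25.1 | 73.4 |
| Friday's | 4.00 | 25.5 | 74.1 |

(readings scatter by 0.5 percentage points)

- a species is counted by the starting material in it: one side product counts as two
- the numbers in the tables scatter by 0.5 percentage points (one standard deviation)
- at the start none of the solid reagent is in solution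
- a reading or a percentage of target counts all its forms, free or not

- share of side product in side product plus target at 50 min
- share of side product in side product plus target at 10 h
- share of side product in side product plus target at 5.0 d
- which of side product and target there is more of at 5.0 d

What do you follow? The fraction left, x, of the starting material charged, so x = c(starting material) divided by its charge. It runs from 1 to zero, and time drops out of the share.

What is your rule? One side product holds two starting materials, so I suppose its route is second order and the target route first order. Then side product per target made is b·x, where b is a selectivity factor.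

What does that give at the end? Integrating over x, the target share of the two products is T = ln(1 + b)/b.

Read it off. Tuesday's last row gives T = 74.8%, so b = 0.743. Sunday's gives T = 58.7%, so b = 1.69.

Is the order real? Divide each b by its charge: 11.1 L mol⁻¹ and 11.3 L mol⁻¹. Two different charges give nearly one value.

And this flask? Its value is 1.12, the branching number b: side product made per target made while x is still 1.

But Friday's run has the same starting material. Why is it different? Friday's T = 74.4% gives b = 0.760. This flask's b is 1.47 times that, and Friday's second catalyst is 1.52 times this flask's. So I take b as growing with the starting material charge and falling with second catalyst, at this solid reagent and free catalyst.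

Your answers? The end share of side product is 32.9%, so target leads. At 10 h the share lies between that and 52.8%.

Where is this weakest? At 50 min, earlier than any reading. I still say 52.8% there.

The forecast says 52.5%, 45%, 32.9% and target, because “the runs can be read as target first order in starting material and side product second order”.

    starting material + free catalyst ⇌ free catalyst + open intermediate (K = 0.392, k = 0.0247 L mol⁻¹ s⁻¹)
    second catalyst + open intermediate ⇌ catalyst intermediate (K = 14.0 L mol⁻¹, k = 0.0610 L mol⁻¹ s⁻¹)
    coupling partner + catalyst intermediate → second catalyst + target (k = 0.0962 L mol⁻¹ s⁻¹)
    crystals ⇌ target, rate k4*(cs4 - [target]) while solid is left; crystals form when [target] > cs4 (solubility = 12.0 mM, k = 0.00335 s⁻¹)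
    starting material + open intermediate → side product (k = 5.71 × 10⁻⁴ L mol⁻¹ s⁻¹)
    solid reagent ⇌ coupling partner, rate k6*(cs6 - [coupling partner]) while solid is left; crystals form when [coupling partner] > cs6 (solubility = 0.0770 M, k = 4.26 × 10⁻⁴ s⁻¹)

The flask gives 62.1%, 45.2% and 32.4%, with target ahead. My 50 min figure falls short by 9.3 percentage points, and at 5.00 d the flask has 0.085% of its starting material left. Now take the neighbour charged with 0.40 M of starting material and the same second catalyst. Its b is 4.47, so the rule asks for 38.0% target, or 0.152 M. That is more than the 0.130 M of solid reagent, the limiting reagent there, which allows 32.5%. That neighbour ends with 32.1% target, 66.7% side product and 0.00166 M coupling partner.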